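## Retrosynthetic overview

1. The last bond is C7–C8: the 15-membered carbocycle is closed by an intramolecular reductive Knoevenagel alkylation of a 3-unsubstituted 4-hydroxy-5,6-dihydropyran-2-one with a tethered, acetal-masked aldehyde (new reaction).
2. The dihydropyranone comes from a β-hydroxy aldehyde and ethyl diazoacetate (Roskamp homologation, then lactonisation). Its anti C4/C24 pair comes from a chelation-controlled Mukaiyama aldol of a west methyl ketone with an east α-chiral aldehyde.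
3. The tetrahydropyran is made by Achmatowicz oxidative ring expansion of a furyl carbinol, followed by C-glycosylation (quaternary C10), α-methylation (C13) and axial ketone reduction (C15).
4. The furyl carbinol (C17, C19) comes from asymmetric 2-(methoxycarbonyl)allylation of 5-methylfurfural and cis-selective hydrogenation; the east aldehyde (C4) from a copper-catalysed asymmetric allylic alkylation.
5. Ring order: furan → γ-lactone (temporary) → six-membered pyranone/tetrahydropyran by ring expansion → δ-lactone → 15-membered carbocycle.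

Atom labels: heavy atoms of the target SMILES counted left to right (C1–C3 propyl, C4, C5, O6, C7, C8, C9, C10, C11, C12, C13, C14, C15, O16, C17, C18, C19, C20, C21, O22, C23, C24, O25, C26, O27, O28).

Assumption: in the two ligand-controlled steps (1 and 11) the ligand antipode is the one that gives the configuration drawn, and the hemiketal from the ring expansion is used as its anomeric mixture.

## Route

Step 1
Reactants: 1 5-methylfuran-2-carbaldehyde; 2 methyl 2-(bromomethyl)prop-2-enoate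
Product: 4 (5S)-3-methylidene-5-(5-methylfuran-2-yl)oxolan-2-one, via hydroxy ester 3 (not isolated)
Conditions: CrCl2 (10 mol%), chiral carbazole-bis(oxazoline) ligand (12 mol%), Mn powder (2 equiv), Me3SiCl (1.5 equiv), THF, rt; then AcOH–H2O, 40 °C
Reagents that add atoms: none
Why: Catalytic asymmetric Nozaki–Hiyama–Kishi-type 2-(alkoxycarbonyl)allylation, in which the ligand-bound allylchromium species adds to one aldehyde face to set C17 (S) and the γ-hydroxy acrylate lactonises on mild acid work-up.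

Step 2
Reactants: 4 (5S)-3-methylidene-5-(5-methylfuran-2-yl)oxolan-2-one
Product: 5 (3S,5S)-3-methyl-5-(5-methylfuran-2-yl)oxolan-2-one
Conditions: H2 (1 atm), RhCl(PPh3)3 (5 mol%), toluene–EtOH, rt
Reagents that add atoms: none
Why: Homogeneous hydrogenation delivers H2 to the exocyclic alkene from the face opposite the furyl group, giving the cis-3,5-disubstituted lactone (sets C19) and leaving the furan intact.

Step 3
Reactants: 5 (3S,5S)-3-methyl-5-(5-methylfuran-2-yl)oxolan-2-one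
Product: 6 (2S,4S)-4-hydroxy-N-methoxy-N,2-dimethyl-4-(5-methylfuran-2-yl)butanamide
Conditions: MeNH(OMe)·HCl (3 equiv), i-PrMgCl (6 equiv), THF, −20 to 0 °C
Reagents that add atoms: N,O-dimethylhydroxylamine hydrochloride, CNOC.Cl
Why: Weinreb aminolysis of the lactone by the magnesium amide frees the C17 hydroxyl needed for ring expansion and keeps C21 at the acid oxidation level so that it survives the later ketone reduction.

Step 4
Reactants: 6 (2S,4S)-4-hydroxy-N-methoxy-N,2-dimethyl-4-(5-methylfuran-2-yl)butanamide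
Product: 7 (2S)-3-[(2S)-6-hydroxy-6-methyl-3-oxo-3,6-dihydro-2H-pyran-2-yl]-N-methoxy-N,2-dimethylpropanamide
Conditions: NBS (1.05 equiv), NaHCO3 (2 equiv), THF–H2O (4:1), 0 °C
Reagents that add atoms: water, O
Why: Achmatowicz oxidative ring expansion, in which bromonium-induced hydration opens the furan to a cis-enedione that recloses through the C17 hydroxyl to the six-membered pyranone hemiketal without touching C17.

Step 5
Reactants: 7 (2S)-3-[(2S)-6-hydroxy-6-methyl-3-oxo-3,6-dihydro-2H-pyran-2-yl]-N-methoxy-N,2-dimethylpropanamide; 8 trimethyl(vinyloxy)silane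
Product: 10 (2S)-3-[(2S,6S)-6-(2,2-dimethoxyethyl)-6-methyl-3-oxo-3,6-dihydro-2H-pyran-2-yl]-N-methoxy-N,2-dimethylpropanamide, via aldehyde 9 (not isolated)
Conditions: BF3·OEt2 (1.5 equiv), CH2Cl2, −78 to −40 °C; then HC(OMe)3, MeOH, −40 to 0 °C; Et3N
Reagents that add atoms: trimethyl orthoformate, COC(OC)OC
Why: Kishi-type C-glycosylation (Mukaiyama addition to the cyclic oxocarbenium ion) with axial attack anti to the C17 side chain gives the 2,6-trans product and sets the quaternary C10, and the β-alkoxy aldehyde is trapped at once as its dimethyl acetal.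

Step 6
Reactants: 10 (2S)-3-[(2S,6S)-6-(2,2-dimethoxyethyl)-6-methyl-3-oxo-3,6-dihydro-2H-pyran-2-yl]-N-methoxy-N,2-dimethylpropanamide
Product: 11 (2S)-3-[(2S,6R)-6-(2,2-dimethoxyethyl)-6-methyl-3-oxooxan-2-yl]-N-methoxy-N,2-dimethylpropanamide
Conditions: H2 (1 atm), 10% Pd/C, EtOAc, rt
Reagents that add atoms: none
Why: Heterogeneous hydrogenation saturates only the conjugated C12=C13 bond (no new stereocentre; the descriptor at C10 changes by priority only).

Step 7
Reactants: 11 (2S)-3-[(2S,6R)-6-(2,2-dimethoxyethyl)-6-methyl-3-oxooxan-2-yl]-N-methoxy-N,2-dimethylpropanamide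
Product: 12 (2S)-3-[(2S,4S,6R)-6-(2,2-dimethoxyethyl)-4,6-dimethyl-3-oxooxan-2-yl]-N-methoxy-N,2-dimethylpropanamide
Conditions: LiN(i-Pr)2 (1.1 equiv), THF, −78 °C; then MeI (3 equiv), −78 to −30 °C
Reagents that add atoms: iodomethane, CI
Why: Kinetic enolate alkylation, in which the base removes a C13 methylene proton rather than the alkoxy-substituted C17 methine and iodomethane enters anti to the axial C9 chain on C10, placing the C13 methyl equatorial and cis to the C17 side chain.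

Step 8
Reactants: 12 (2S)-3-[(2S,4S,6R)-6-(2,2-dimethoxyethyl)-4,6-dimethyl-3-oxooxan-2-yl]-N-methoxy-N,2-dimethylpropanamide
Product: 14 (3S)-4-[(2S,3S,4S,6R)-6-(2,2-dimethoxyethyl)-3-hydroxy-4,6-dimethyloxan-2-yl]-3-methylbutan-2-one, via hydroxy amide 13 (not isolated)
Conditions: LiBH(s-Bu)3 (1.2 equiv), THF, −78 °C; then MeMgBr (4 equiv), −78 to 0 °C; aqueous work-up
Reagents that add atoms: methylmagnesium bromide, C[Mg]Br
Why: The bulky hydride attacks the ketone from the equatorial side between its two equatorial neighbours to give the axial C15 alcohol, and the Grignard addition to the Weinreb amide then stops at the chelated adduct, so the methyl ketone appears only on work-up.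

Step 9
Reactants: 14 (3S)-4-[(2S,3S,4S,6R)-6-(2,2-dimethoxyethyl)-3-hydroxy-4,6-dimethyloxan-2-yl]-3-methylbutan-2-one
Product: 15 {[(3S)-4-{(2S,3S,4S,6R)-6-(2,2-dimethoxyethyl)-4,6-dimethyl-3-[(trimethylsilyl)oxy]oxan-2-yl}-3-methylbut-1-en-2-yl]oxy}trimethylsilane
Conditions: LiN(i-Pr)2 (2.3 equiv), Me3SiCl (3 equiv, present from the start), THF, −78 °C
Reagents that add atoms: chlorotrimethylsilane, C[Si](C)(C)Cl
Why: Kinetic deprotonation at the methyl group (C23) with in situ silylation gives the less substituted enol silane without enolising the C19 methine, and the C15 alkoxide is silylated as well.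

Step 10
Reactants: 16 (2E)-1,4-dibromobut-2-ene
Product: 17 1-({[(2E)-4-bromobut-2-en-1-yl]oxy}methyl)-4-methoxybenzene
Conditions: NaH (1.1 equiv), THF, 0 °C; then 16 (3 equiv), 0 °C to rt
Reagents that add atoms: 4-methoxybenzyl alcohol, COc1ccc(CO)cc1
Why: Williamson etherification with excess dibromide gives the mono-ether, whose ether oxygen later becomes the C5 oxygen.

Step 11
Reactants: 17 1-({[(2E)-4-bromobut-2-en-1-yl]oxy}methyl)-4-methoxybenzene; 18 propylmagnesium bromide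
Product: 19 1-methoxy-4-({[(2R)-2-ethenylpentyl]oxy}methyl)benzene
Conditions: CuBr·SMe2 (1 mol%), TaniaPhos (1.2 mol%), CH2Cl2, −78 °C
Reagents that add atoms: none
Why: Copper-catalysed asymmetric allylic alkylation (SN2′) of the allylic bromide by the Grignard reagent gives the branched alkene and sets C4 under ligand control.

Step 12
Reactants: 19 1-methoxy-4-({[(2R)-2-ethenylpentyl]oxy}methyl)benzene
Product: 20 (2S)-2-{[(4-methoxyphenyl)methoxy]methyl}pentanal
Conditions: O3, CH2Cl2, −78 °C; then PPh3, −78 °C to rt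
Reagents that add atoms: ozone, [O-][O+]=O
Why: Ozonolysis with neutral reductive work-up cleaves the vinyl group to the aldehyde (C24) without epimerising the α-stereocentre.

Step 13
Reactants: 15 {[(3S)-4-{(2S,3S,4S,6R)-6-(2,2-dimethoxyethyl)-4,6-dimethyl-3-[(trimethylsilyl)oxy]oxan-2-yl}-3-methylbut-1-en-2-yl]oxy}trimethylsilane; 20 (2S)-2-{[(4-methoxyphenyl)methoxy]methyl}pentanal
Product: 21 (2S,5R,6S)-1-[(2S,3S,4S,6R)-6-(2,2-dimethoxyethyl)-3-hydroxy-4,6-dimethyloxan-2-yl]-5-hydroxy-6-{[(4-methoxybenzyl)oxy]methyl}-2-methylnonan-3-one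
Conditions: MgBr2·OEt2 (3 equiv), CH2Cl2, −78 to −30 °C; then PPTS (cat.), MeOH, 0 °C
Reagents that add atoms: none
Why: Chelation-controlled Mukaiyama aldol, in which MgBr2 ties the aldehyde and ether oxygens into a six-membered chelate and the enol silane attacks anti to the propyl group, giving the anti-Felkin adduct with C24 (R) anti to C4; methanolysis then removes both silyl groups while the acetal stays.

Step 14
Reactants: 21 (2S,5R,6S)-1-[(2S,3S,4S,6R)-6-(2,2-dimethoxyethyl)-3-hydroxy-4,6-dimethyloxan-2-yl]-5-hydroxy-6-{[(4-methoxybenzyl)oxy]methyl}-2-methylnonan-3-one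
Product: 22 (2S,5R,6S)-1-[(2S,3S,4S,6R)-6-(2,2-dimethoxyethyl)-3-hydroxy-4,6-dimethyloxan-2-yl]-5-hydroxy-6-(hydroxymethyl)-2-methylnonan-3-one
Conditions: DDQ (1.3 equiv), CH2Cl2–pH 7 buffer (10:1), 0 °C
Reagents that add atoms: none
Why: Oxidative cleavage of the 4-methoxybenzyl ether under wet buffered conditions frees the primary C5 alcohol without forming the benzylidene acetal.

Step 15
Reactants: 22 (2S,5R,6S)-1-[(2S,3S,4S,6R)-6-(2,2-dimethoxyethyl)-3-hydroxy-4,6-dimethyloxan-2-yl]-5-hydroxy-6-(hydroxymethyl)-2-methylnonan-3-one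
Product: 23 (2R,3R,6S)-7-[(2S,3S,4S,6R)-6-(2,2-dimethoxyethyl)-3-hydroxy-4,6-dimethyloxan-2-yl]-3-hydroxy-6-methyl-5-oxo-2-propylheptanal
Conditions: TEMPO (0.2 equiv), PhI(OAc)2 (1.2 equiv), CH2Cl2, 0 °C to rt
Reagents that add atoms: none
Why: Oxoammonium oxidation is selective for the primary alcohol over the two secondary ones and does not epimerise C4.

Step 16
Reactants: 23 (2R,3R,6S)-7-[(2S,3S,4S,6R)-6-(2,2-dimethoxyethyl)-3-hydroxy-4,6-dimethyloxan-2-yl]-3-hydroxy-6-methyl-5-oxo-2-propylheptanal; 24 ethyl diazoacetate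
Product: 26 (5R,6R)-6-{(3S)-4-[(2S,3S,4S,6R)-6-(2,2-dimethoxyethyl)-3-hydroxy-4,6-dimethyloxan-2-yl]-3-methyl-2-oxobutyl}-4-hydroxy-5-propyl-5,6-dihydro-2H-pyran-2-one, via keto ester 25 (not isolated)
Conditions: SnCl2 (0.2 equiv), CH2Cl2, rt; then K2CO3 (1.5 equiv), MeOH, 0 °C; AcOH (3 equiv)
Reagents that add atoms: none
Why: Roskamp homologation (Lewis-acid-promoted addition of the diazo ester to the aldehyde, then 1,2-hydride shift with loss of N2) gives the β-keto ester, which lactonises onto the C24 hydroxyl by base-mediated transesterification.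

Step 17
Reactants: 26 (5R,6R)-6-{(3S)-4-[(2S,3S,4S,6R)-6-(2,2-dimethoxyethyl)-3-hydroxy-4,6-dimethyloxan-2-yl]-3-methyl-2-oxobutyl}-4-hydroxy-5-propyl-5,6-dihydro-2H-pyran-2-one
Product: 29 target, via aldehyde 27 (not isolated), via alkylidene dione 28 (not isolated)
Conditions: CF3CO2H (10 mM), H2O (50 mM), Hantzsch ester (diethyl 2,6-dimethyl-1,4-dihydropyridine-3,5-dicarboxylate, 1.5 equiv), CH2Cl2–CF3CH2OH (4:1), 35 °C, 26 added by syringe pump over 12 h (final 1 mM)
Reagents that add atoms: none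
Why: Proposed new method: a macrocyclising reductive Knoevenagel alkylation in which aqueous acid unmasks the C8 aldehyde at high dilution, the strongly enolised β-keto lactone (pKa about 5) condenses through C7 to the 15-membered alkylidene-1,3-dione, and this very electrophilic alkene is reduced irreversibly by conjugate hydride transfer from the Hantzsch ester before it can add a second dione, so the reversible condensation is funnelled to the C7–C8 alkylated macrocycle, with no amine present so that the β-alkoxy aldehyde cannot open the tetrahydropyran through an enamine; the closest known reaction is the intermolecular three-component reductive alkylation of cyclic 1,3-dicarbonyls with aldehydes and Hantzsch ester (Knoevenagel condensation, then transfer hydrogenation), which has not been used to close a macrocycle.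

## Compound list

1 | 5-methylfuran-2-carbaldehyde | Cc1ccc(C=O)o1 | starting material
2 | methyl 2-(bromomethyl)prop-2-enoate | C=C(CBr)C(=O)OC | starting material
3 | methyl (4S)-4-hydroxy-2-methylidene-4-(5-methylfuran-2-yl)butanoate | Cc1ccc(o1)[C@@H](O)CC(=C)C(=O)OC | intermediate
4 | (5S)-3-methylidene-5-(5-methylfuran-2-yl)oxolan-2-one | Cc1ccc(o1)[C@@H]1CC(=C)C(=O)O1 | intermediate
5 | (3S,5S)-3-methyl-5-(5-methylfuran-2-yl)oxolan-2-one (cis) | Cc1ccc(o1)[C@@H]1C[C@H](C)C(=O)O1 | intermediate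
6 | (2S,4S)-4-hydroxy-N-methoxy-N,2-dimethyl-4-(5-methylfuran-2-yl)butanamide | Cc1ccc(o1)[C@@H](O)C[C@H](C)C(=O)N(C)OC | intermediate
7 | (2S)-3-[(2S)-6-hydroxy-6-methyl-3-oxo-3,6-dihydro-2H-pyran-2-yl]-N-methoxy-N,2-dimethylpropanamide (both C6 anomers) | C[C@@H](C[C@@H]1OC(C)(O)C=CC1=O)C(=O)N(C)OC | intermediate
8 | trimethyl(vinyloxy)silane | C=CO[Si](C)(C)C | starting material
9 | (2S)-N-methoxy-N,2-dimethyl-3-[(2S,6S)-6-methyl-3-oxo-6-(2-oxoethyl)-3,6-dihydro-2H-pyran-2-yl]propanamide | C[C@@H](C[C@@H]1O[C@@](C)(CC=O)C=CC1=O)C(=O)N(C)OC | intermediate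
10 | (2S)-3-[(2S,6S)-6-(2,2-dimethoxyethyl)-6-methyl-3-oxo-3,6-dihydro-2H-pyran-2-yl]-N-methoxy-N,2-dimethylpropanamide | C[C@@H](C[C@@H]1O[C@@](C)(CC(OC)OC)C=CC1=O)C(=O)N(C)OC | intermediate
11 | (2S)-3-[(2S,6R)-6-(2,2-dimethoxyethyl)-6-methyl-3-oxooxan-2-yl]-N-methoxy-N,2-dimethylpropanamide | C[C@@H](C[C@@H]1O[C@@](C)(CC(OC)OC)CCC1=O)C(=O)N(C)OC | intermediate
12 | (2S)-3-[(2S,4S,6R)-6-(2,2-dimethoxyethyl)-4,6-dimethyl-3-oxooxan-2-yl]-N-methoxy-N,2-dimethylpropanamide | C[C@@H](C[C@@H]1O[C@@](C)(CC(OC)OC)C[C@H](C)C1=O)C(=O)N(C)OC | intermediate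
13 | (2S)-3-[(2S,3S,4S,6R)-6-(2,2-dimethoxyethyl)-3-hydroxy-4,6-dimethyloxan-2-yl]-N-methoxy-N,2-dimethylpropanamide | C[C@@H](C[C@@H]1O[C@@](C)(CC(OC)OC)C[C@H](C)[C@@H]1O)C(=O)N(C)OC | intermediate
14 | (3S)-4-[(2S,3S,4S,6R)-6-(2,2-dimethoxyethyl)-3-hydroxy-4,6-dimethyloxan-2-yl]-3-methylbutan-2-one | C[C@@H](C[C@@H]1O[C@@](C)(CC(OC)OC)C[C@H](C)[C@@H]1O)C(C)=O | intermediate
15 | {[(3S)-4-{(2S,3S,4S,6R)-6-(2,2-dimethoxyethyl)-4,6-dimethyl-3-[(trimethylsilyl)oxy]oxan-2-yl}-3-methylbut-1-en-2-yl]oxy}trimethylsilane | C[C@@H](C[C@@H]1O[C@@](C)(CC(OC)OC)C[C@H](C)[C@@H]1O[Si](C)(C)C)C(=C)O[Si](C)(C)C | intermediate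
16 | (2E)-1,4-dibromobut-2-ene | BrC/C=C/CBr | starting material
17 | 1-({[(2E)-4-bromobut-2-en-1-yl]oxy}methyl)-4-methoxybenzene | BrC/C=C/COCc1ccc(OC)cc1 | intermediate
18 | propylmagnesium bromide | CCC[Mg]Br | starting material
19 | 1-methoxy-4-({[(2R)-2-ethenylpentyl]oxy}methyl)benzene | CCC[C@H](C=C)COCc1ccc(OC)cc1 | intermediate
20 | (2S)-2-{[(4-methoxyphenyl)methoxy]methyl}pentanal | CCC[C@H](C=O)COCc1ccc(OC)cc1 | intermediate
21 | (2S,5R,6S)-1-[(2S,3S,4S,6R)-6-(2,2-dimethoxyethyl)-3-hydroxy-4,6-dimethyloxan-2-yl]-5-hydroxy-6-{[(4-methoxybenzyl)oxy]methyl}-2-methylnonan-3-one | C[C@@H](C[C@@H]1O[C@@](C)(CC(OC)OC)C[C@H](C)[C@@H]1O)C(=O)C[C@@H](O)[C@@H](CCC)COCc1ccc(OC)cc1 | intermediate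
22 | (2S,5R,6S)-1-[(2S,3S,4S,6R)-6-(2,2-dimethoxyethyl)-3-hydroxy-4,6-dimethyloxan-2-yl]-5-hydroxy-6-(hydroxymethyl)-2-methylnonan-3-one | C[C@@H](C[C@@H]1O[C@@](C)(CC(OC)OC)C[C@H](C)[C@@H]1O)C(=O)C[C@@H](O)[C@@H](CCC)CO | intermediate
23 | (2R,3R,6S)-7-[(2S,3S,4S,6R)-6-(2,2-dimethoxyethyl)-3-hydroxy-4,6-dimethyloxan-2-yl]-3-hydroxy-6-methyl-5-oxo-2-propylheptanal | C[C@@H](C[C@@H]1O[C@@](C)(CC(OC)OC)C[C@H](C)[C@@H]1O)C(=O)C[C@@H](O)[C@@H](CCC)C=O | intermediate
24 | ethyl diazoacetate | CCOC(=O)C=[N+]=[N-] | starting material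
25 | ethyl (4R,5R,8S)-9-[(2S,3S,4S,6R)-6-(2,2-dimethoxyethyl)-3-hydroxy-4,6-dimethyloxan-2-yl]-5-hydroxy-8-methyl-3,7-dioxo-4-propylnonanoate | C[C@@H](C[C@@H]1O[C@@](C)(CC(OC)OC)C[C@H](C)[C@@H]1O)C(=O)C[C@@H](O)[C@@H](CCC)C(=O)CC(=O)OCC | intermediate
26 | (5R,6R)-6-{(3S)-4-[(2S,3S,4S,6R)-6-(2,2-dimethoxyethyl)-3-hydroxy-4,6-dimethyloxan-2-yl]-3-methyl-2-oxobutyl}-4-hydroxy-5-propyl-5,6-dihydro-2H-pyran-2-one | C[C@@H](C[C@@H]1O[C@@](C)(CC(OC)OC)C[C@H](C)[C@@H]1O)C(=O)C[C@H]2OC(=O)C=C(O)[C@@H]2CCC | intermediate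
27 | (5R,6R)-4-hydroxy-6-{(3S)-4-[(2S,3S,4S,6R)-3-hydroxy-4,6-dimethyl-6-(2-oxoethyl)oxan-2-yl]-3-methyl-2-oxobutyl}-5-propyl-5,6-dihydro-2H-pyran-2-one | C[C@@H](C[C@@H]1O[C@@](C)(CC=O)C[C@H](C)[C@@H]1O)C(=O)C[C@H]2OC(=O)C=C(O)[C@@H]2CCC | intermediate
28 | macrocyclic 3-alkylidene-pyran-2,4-dione (C7=C8 alkene, C5 ketone; all stereocentres as in 29; alkene geometry not defined) | CCC[C@H]1C(=O)C2=CC[C@@]3(C)C[C@H](C)[C@H](O)[C@H](C[C@H](C)C(=O)C[C@H]1OC2=O)O3 | intermediate
29 | target | CCC[C@H]1C(O)=C2CC[C@@]3(C)C[C@H](C)[C@H](O)[C@H](C[C@H](C)C(=O)C[C@H]1OC2=O)O3 | target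

## Step count and risks

Total step count: 17. Longest linear sequence: 14 steps (steps 1–9, then 13–17); steps 10–12 make the east aldehyde.

The three steps most likely to fail, each with a fallback:

**Step 17 (new macrocyclisation).** The risks are oligomerisation and acid- or enol-mediated opening of the tetrahydropyran at the β-alkoxy aldehyde. The fallback uses known chemistry, sets out from 26 and returns at 29. Aqueous CF3CO2H hydrolyses the acetal and aldehyde 27 is isolated. NaBH(OAc)3 reduces only the aldehyde to the 2-hydroxyethyl pyranone F9. I2/PPh3/imidazole converts the primary alcohol into the 2-iodoethyl pyranone F10. Cs2CO3 in MeCN at 1 mM then closes the ring by the classical intramolecular C-alkylation of a cyclic 1,3-dicarbonyl to give 29. No C8 carbonyl is present in the ring-closing event; O-alkylation is the by-product to watch.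

**Step 7 (facial selectivity of the C13 methylation).** If the methyl group enters on the wrong face, C13 is set instead by a hydroxyl-directed hydrogenation. This fallback sets out from enone 10 and returns at 12, replacing steps 6 and 7. I2/pyridine gives the 4-iodo enone F1. Suzuki coupling with trimethylboroxine (Pd(PPh3)4, K2CO3) gives the 4-methyl enone F2. Luche reduction (NaBH4, CeCl3·7H2O), with hydride anti to the pseudo-axial C9 chain, gives the allylic alcohol F3 with the hydroxyl on the face of that chain. Hydrogenation with [Ir(cod)(PCy3)(py)]PF6 delivers hydrogen to C13 from the hydroxyl face, giving the saturated alcohol F4 with the methyl group on the required face. Dess–Martin oxidation then gives ketone 12 under non-epimerising conditions.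

**Step 16 (Roskamp on an unprotected β-hydroxy aldehyde, then basic lactonisation).** If 23 dehydrates, dimerises or undergoes retro-aldol, the secondary alcohols are protected first. This fallback sets out from 21 and returns at 26, replacing steps 14–16. Et3SiOTf/2,6-lutidine gives the bis(triethylsilyl) ether F5. DDQ gives the primary alcohol F6. Dess–Martin periodinane gives the β-silyloxy aldehyde F7, a well-precedented Roskamp substrate. SnCl2/ethyl diazoacetate gives the silylated β-keto ester F8. HF·pyridine followed by K2CO3/MeOH removes both silyl groups and lactonises to 26.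

Further compounds
F1 | step 7 | (2S)-3-[(2S,6S)-6-(2,2-dimethoxyethyl)-4-iodo-6-methyl-3-oxo-3,6-dihydro-2H-pyran-2-yl]-N-methoxy-N,2-dimethylpropanamide | C[C@@H](C[C@@H]1O[C@@](C)(CC(OC)OC)C=C(I)C1=O)C(=O)N(C)OC
F2 | step 7 | (2S)-3-[(2S,6S)-6-(2,2-dimethoxyethyl)-4,6-dimethyl-3-oxo-3,6-dihydro-2H-pyran-2-yl]-N-methoxy-N,2-dimethylpropanamide | C[C@@H](C[C@@H]1O[C@@](C)(CC(OC)OC)C=C(C)C1=O)C(=O)N(C)OC
F3 | step 7 | (2S)-3-[(2S,3R,6S)-6-(2,2-dimethoxyethyl)-3-hydroxy-4,6-dimethyl-3,6-dihydro-2H-pyran-2-yl]-N-methoxy-N,2-dimethylpropanamide | C[C@@H](C[C@@H]1O[C@@](C)(CC(OC)OC)C=C(C)[C@H]1O)C(=O)N(C)OC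
F4 | step 7 | (2S)-3-[(2S,3R,4S,6R)-6-(2,2-dimethoxyethyl)-3-hydroxy-4,6-dimethyloxan-2-yl]-N-methoxy-N,2-dimethylpropanamide | C[C@@H](C[C@@H]1O[C@@](C)(CC(OC)OC)C[C@H](C)[C@H]1O)C(=O)N(C)OC
F5 | step 16 | (2S,5R,6S)-1-{(2S,3S,4S,6R)-6-(2,2-dimethoxyethyl)-4,6-dimethyl-3-[(triethylsilyl)oxy]oxan-2-yl}-6-{[(4-methoxybenzyl)oxy]methyl}-2-methyl-5-[(triethylsilyl)oxy]nonan-3-one | C[C@@H](C[C@@H]1O[C@@](C)(CC(OC)OC)C[C@H](C)[C@@H]1O[Si](CC)(CC)CC)C(=O)C[C@@H](O[Si](CC)(CC)CC)[C@@H](CCC)COCc1ccc(OC)cc1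
F6 | step 16 | (2S,5R,6S)-1-{(2S,3S,4S,6R)-6-(2,2-dimethoxyethyl)-4,6-dimethyl-3-[(triethylsilyl)oxy]oxan-2-yl}-6-(hydroxymethyl)-2-methyl-5-[(triethylsilyl)oxy]nonan-3-one | C[C@@H](C[C@@H]1O[C@@](C)(CC(OC)OC)C[C@H](C)[C@@H]1O[Si](CC)(CC)CC)C(=O)C[C@@H](O[Si](CC)(CC)CC)[C@@H](CCC)CO
F7 | step 16 | (2R,3R,6S)-7-{(2S,3S,4S,6R)-6-(2,2-dimethoxyethyl)-4,6-dimethyl-3-[(triethylsilyl)oxy]oxan-2-yl}-6-methyl-5-oxo-2-propyl-3-[(triethylsilyl)oxy]heptanal | C[C@@H](C[C@@H]1O[C@@](C)(CC(OC)OC)C[C@H](C)[C@@H]1O[Si](CC)(CC)CC)C(=O)C[C@@H](O[Si](CC)(CC)CC)[C@@H](CCC)C=O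
F8 | step 16 | ethyl (4R,5R,8S)-9-{(2S,3S,4S,6R)-6-(2,2-dimethoxyethyl)-4,6-dimethyl-3-[(triethylsilyl)oxy]oxan-2-yl}-8-methyl-3,7-dioxo-4-propyl-5-[(triethylsilyl)oxy]nonanoate | C[C@@H](C[C@@H]1O[C@@](C)(CC(OC)OC)C[C@H](C)[C@@H]1O[Si](CC)(CC)CC)C(=O)C[C@@H](O[Si](CC)(CC)CC)[C@@H](CCC)C(=O)CC(=O)OCC
F9 | step 17 | (5R,6R)-4-hydroxy-6-{(3S)-4-[(2S,3S,4S,6R)-3-hydroxy-6-(2-hydroxyethyl)-4,6-dimethyloxan-2-yl]-3-methyl-2-oxobutyl}-5-propyl-5,6-dihydro-2H-pyran-2-one | C[C@@H](C[C@@H]1O[C@@](C)(CCO)C[C@H](C)[C@@H]1O)C(=O)C[C@H]2OC(=O)C=C(O)[C@@H]2CCC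
F10 | step 17 | (5R,6R)-4-hydroxy-6-{(3S)-4-[(2S,3S,4S,6R)-3-hydroxy-6-(2-iodoethyl)-4,6-dimethyloxan-2-yl]-3-methyl-2-oxobutyl}-5-propyl-5,6-dihydro-2H-pyran-2-one | C[C@@H](C[C@@H]1O[C@@](C)(CCI)C[C@H](C)[C@@H]1O)C(=O)C[C@H]2OC(=O)C=C(O)[C@@H]2CCC
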